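**Strategy.** Everything rests on disconnecting the C4–C5 bond of the quinone ring, numbered from C1 (the carbonyl between chain-bearing C2 and C6–H) to C4 (the carbonyl between the methoxy carbons C3 and C5). The key step heats a cyclobutenone in which C4 is the ring carbonyl, C3 carries methoxy, C2 the side chain, and C1 is a quaternary silyloxy carbon bearing C6=C5 as a (Z)-2-methoxyvinyl group; ring opening to a dienylketene and six-electron closure build the fully substituted benzene ring, at the hydroquinone level, in one operation. The aryl ketone travels as a dioxolane, and the reversed substituent order comes from two successive organolithium additions to dimethyl squarate followed by a carbonyl transposition.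

Key step: step 7

Remark: the target is achiral and every chiral intermediate is racemic. The ring numbering C1–C6 used in the discussion is the one defined above and differs from the locants in the systematic names.

**Step 1**
Reactants: 1 methyl vinyl ether
Product: 3 (Z)-1-bromo-2-methoxyethene, via 1,2-dibromo-1-methoxyethane 2 (not isolated)
Conditions: Br2, pentane, −78 °C; then PhNEt2, 0 → 95 °C, distil
Reagents that add atoms: bromine, BrBr
Why: Electrophilic bromination of the enol ether followed by amine-induced dehydrobromination (ionisation of the α-bromo ether and loss of the neighbouring proton) is the standard entry to cis-2-alkoxyvinyl bromides and should favour the Z isomer, while any E isomer is harmless later because its lithio derivative fragments to acetylene and methoxide.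

**Step 2**
Reactants: 4 veratrole; 5 3-chloropropanoyl chloride
Product: 6 3-chloro-1-(3,4-dimethoxyphenyl)propan-1-one
Conditions: AlCl3, CH2Cl2, 0 °C
Reagents that add atoms: none
Why: Friedel–Crafts acylation of veratrole should occur para to one methoxy group, the unhindered activated position, and the ketone formed is deactivated towards a second acylation.

**Step 3**
Reactants: 6 3-chloro-1-(3,4-dimethoxyphenyl)propan-1-one
Product: 7 2-(2-chloroethyl)-2-(3,4-dimethoxyphenyl)-1,3-dioxolane
Conditions: HOCH2CH2OH, TsOH·H2O (cat.), PhH, reflux, Dean–Stark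
Reagents that add atoms: ethylene glycol, OCCO
Why: Acid-catalysed ketalisation with azeotropic removal of water masks the aryl ketone against the organolithium chemistry to come, and the primary chloride is inert to these conditions.

**Step 4**
Reactants: 7 2-(2-chloroethyl)-2-(3,4-dimethoxyphenyl)-1,3-dioxolane
Product: 8 2-(3,4-dimethoxyphenyl)-2-(2-iodoethyl)-1,3-dioxolane
Conditions: NaI, NaHCO3 (trace), butan-2-one, reflux
Reagents that add atoms: sodium iodide, [Na+].[I-]
Why: Finkelstein halide exchange (SN2) at the unhindered primary carbon is driven by precipitation of NaCl and supplies the iodide needed for clean low-temperature iodine–lithium exchange.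

**Step 5**
Reactants: 3 (Z)-1-bromo-2-methoxyethene; 9 dimethyl squarate
Product: 12 racemic 2,3-dimethoxy-4-[(Z)-2-methoxyvinyl]-4-(trimethylsilyloxy)cyclobut-2-en-1-one, via (Z)-2-methoxyvinyllithium 10 (not isolated), via squarate-adduct lithium alkoxide 11 (not isolated)
Conditions: n-BuLi, Et2O, −78 °C; 9, THF, −78 °C; then TMSCl, −78 → 0 °C; cold aq. NaHCO3 work-up
Reagents that add atoms: chlorotrimethylsilane, C[Si](C)(C)Cl
Why: Bromine–lithium exchange should give the configurationally stable cis-2-methoxyvinyllithium (internal O–Li coordination, no anti-periplanar leaving group), which adds 1,2 to one carbonyl of the squarate ester as organolithiums do, and the tertiary alkoxide is O-silylated in the flask; the new quaternary carbon forms as a racemate and is destroyed in step 7.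

**Step 6**
Reactants: 8 2-(3,4-dimethoxyphenyl)-2-(2-iodoethyl)-1,3-dioxolane; 12 racemic 2,3-dimethoxy-4-[(Z)-2-methoxyvinyl]-4-(trimethylsilyloxy)cyclobut-2-en-1-one
Product: 16 racemic 3-{2-[2-(3,4-dimethoxyphenyl)-1,3-dioxolan-2-yl]ethyl}-2-methoxy-4-[(Z)-2-methoxyvinyl]-4-(trimethylsilyloxy)cyclobut-2-en-1-one, via ketal-masked alkyllithium 13 (not isolated), via second-adduct lithium alkoxide 14 (not isolated), via allylic trifluoroacetate 15 (not isolated)
Conditions: 8, t-BuLi (2 equiv), Et2O–pentane, −78 °C; add 12, THF, −78 °C; (CF3CO)2O (1.1 equiv), −78 °C; aq. NaHCO3, −78 → 0 °C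
Reagents that add atoms: water, O
Why: Iodine–lithium exchange gives the primary alkyllithium, which adds 1,2 to the remaining vinylogous-ester carbonyl, and O-trifluoroacetylation of the alkoxide, ionisation to the methoxy-stabilised cyclobutenyl cation and hydrolysis at the distal methoxy carbon on quench (allylic 1,3-carbonyl transposition of squarate adducts) should place the carbonyl next to the silyloxy carbon; the diastereomers of 14 converge because one sp3 carbon becomes sp2, and the cold, acid-free protocol is meant to outrun silyl migration and spare the enol ether and the dioxolane.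

**Step 7**
Reactants: 16 racemic 3-{2-[2-(3,4-dimethoxyphenyl)-1,3-dioxolan-2-yl]ethyl}-2-methoxy-4-[(Z)-2-methoxyvinyl]-4-(trimethylsilyloxy)cyclobut-2-en-1-one
Product: 19 3-{2-[2-(3,4-dimethoxyphenyl)-1,3-dioxolan-2-yl]ethyl}-2,6-dimethoxy-4-(trimethylsilyloxy)phenol, via dienylketene 17 (not isolated), via cyclohexa-2,4-dienone 18 (not isolated)
Conditions: PhMe (degassed, dilute), 110 °C
Reagents that add atoms: none
Why: Heating should open the cyclobutenone by a conrotatory four-electron electrocyclic cleavage of the C4–C1 bond (ring numbering of the overview), the silyloxy donor rotating outward so that the methoxyvinyl group lies cis to the ketene in 17. The ketene carbon C4 then bonds to the methoxy-bearing alkene terminus C5 in a disrotatory six-electron electrocyclisation, a six-membered carbocyclic closure in which the sp-hybridised ketene terminus leaves room for the inward Z-methoxy group, and dienone 18 aromatises by tautomerisation (C5–H to the C4 oxygen). The closest known reaction type is the thermal ring expansion of 4-alkenyl- and 4-aryl-4-oxycyclobutenones to hydroquinone derivatives (Moore rearrangement). No stereocentre is created: the quaternary carbon of 16 and the C5 centre of 18 both become sp2, so the racemic precursor converges on one achiral product. The step needs regiocontrol, which is built into 16 because the ketene can only arise from the carbonyl beside the methoxy carbon and can only reach the vinyl terminus, and it needs the ketene to cyclise before it is intercepted, which dilute, degassed, aprotic conditions should secure.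

**Step 8**
Reactants: 19 3-{2-[2-(3,4-dimethoxyphenyl)-1,3-dioxolan-2-yl]ethyl}-2,6-dimethoxy-4-(trimethylsilyloxy)phenol
Product: 21 3-{2-[2-(3,4-dimethoxyphenyl)-1,3-dioxolan-2-yl]ethyl}-2,6-dimethoxycyclohexa-2,5-diene-1,4-dione, via hydroquinone 20 (not isolated)
Conditions: TBAF, AcOH, THF, 0 °C; then Ag2O, MgSO4, rt
Reagents that add atoms: none
Why: Buffered fluoride cleaves the labile aryl silyl ether and Ag2O then dehydrogenates the electron-rich hydroquinone to the para-quinone under neutral conditions (hydroquinone oxidation), the ketone staying masked so that the phenol ortho to the side chain cannot close onto it to give a chroman hemiketal or flavene.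

**Step 9**
Reactants: 21 3-{2-[2-(3,4-dimethoxyphenyl)-1,3-dioxolan-2-yl]ethyl}-2,6-dimethoxycyclohexa-2,5-diene-1,4-dione
Product: 22 evelynin, 3-[3-(3,4-dimethoxyphenyl)-3-oxopropyl]-2,6-dimethoxycyclohexa-2,5-diene-1,4-dione
Conditions: 0.5 M HCl, THF–H2O, rt
Reagents that add atoms: water, O
Why: Acid-catalysed ketal hydrolysis is fast at the electron-rich benzylic ketal carbon and should release the aryl ketone under conditions too mild to hydrolyse the vinylogous-ester methoxy groups of the quinone.

**Compound list**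

1 | methyl vinyl ether | COC=C | starting material
2 | 1,2-dibromo-1-methoxyethane (racemic) | COC(Br)CBr | intermediate
3 | (Z)-1-bromo-2-methoxyethene | CO/C=C\Br | intermediate
4 | veratrole (1,2-dimethoxybenzene) | COc1ccccc1OC | starting material
5 | 3-chloropropanoyl chloride | O=C(Cl)CCCl | starting material
6 | 3-chloro-1-(3,4-dimethoxyphenyl)propan-1-one | COc1ccc(C(=O)CCCl)cc1OC | intermediate
7 | 2-(2-chloroethyl)-2-(3,4-dimethoxyphenyl)-1,3-dioxolane | COc1ccc(C2(CCCl)OCCO2)cc1OC | intermediate
8 | 2-(3,4-dimethoxyphenyl)-2-(2-iodoethyl)-1,3-dioxolane | COc1ccc(C2(CCI)OCCO2)cc1OC | intermediate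
9 | dimethyl squarate | COC1=C(OC)C(=O)C1=O | starting material
10 | (Z)-2-methoxyvinyllithium | CO/C=C\[Li] | intermediate
11 | lithium 2,3-dimethoxy-1-[(Z)-2-methoxyvinyl]-4-oxocyclobut-2-en-1-olate (racemic) | CO/C=C\C1([O-])C(OC)=C(OC)C1=O.[Li+] | intermediate
12 | 2,3-dimethoxy-4-[(Z)-2-methoxyvinyl]-4-(trimethylsilyloxy)cyclobut-2-en-1-one (racemic) | CO/C=C\C1(O[Si](C)(C)C)C(OC)=C(OC)C1=O | intermediate
13 | {2-[2-(3,4-dimethoxyphenyl)-1,3-dioxolan-2-yl]ethyl}lithium | [Li]CCC1(OCCO1)c1ccc(OC)c(OC)c1 | intermediate
14 | lithium 1-{2-[2-(3,4-dimethoxyphenyl)-1,3-dioxolan-2-yl]ethyl}-2,3-dimethoxy-4-[(Z)-2-methoxyvinyl]-4-(trimethylsilyloxy)cyclobut-2-en-1-olate (racemic diastereomer mixture) | CO/C=C\C1(O[Si](C)(C)C)C(OC)=C(OC)C1([O-])CCC2(OCCO2)c2ccc(OC)c(OC)c2.[Li+] | intermediate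
15 | 1-{2-[2-(3,4-dimethoxyphenyl)-1,3-dioxolan-2-yl]ethyl}-2,3-dimethoxy-4-[(Z)-2-methoxyvinyl]-4-(trimethylsilyloxy)cyclobut-2-en-1-yl trifluoroacetate (racemic diastereomer mixture) | CO/C=C\C1(O[Si](C)(C)C)C(OC)=C(OC)C1(OC(=O)C(F)(F)F)CCC2(OCCO2)c2ccc(OC)c(OC)c2 | intermediate
16 | 3-{2-[2-(3,4-dimethoxyphenyl)-1,3-dioxolan-2-yl]ethyl}-2-methoxy-4-[(Z)-2-methoxyvinyl]-4-(trimethylsilyloxy)cyclobut-2-en-1-one (racemic) | CO/C=C\C1(O[Si](C)(C)C)C(CCC2(OCCO2)c2ccc(OC)c(OC)c2)=C(OC)C1=O | intermediate
17 | (3E,5Z)-3-{2-[2-(3,4-dimethoxyphenyl)-1,3-dioxolan-2-yl]ethyl}-2,6-dimethoxy-4-(trimethylsilyloxy)hexa-1,3,5-trien-1-one | O=C=C(OC)/C(CCC2(OCCO2)c2ccc(OC)c(OC)c2)=C(/O[Si](C)(C)C)\C=C/OC | intermediate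
18 | 3-{2-[2-(3,4-dimethoxyphenyl)-1,3-dioxolan-2-yl]ethyl}-2,6-dimethoxy-4-(trimethylsilyloxy)cyclohexa-2,4-dien-1-one (racemic) | COC1C=C(O[Si](C)(C)C)C(CCC2(OCCO2)c2ccc(OC)c(OC)c2)=C(OC)C1=O | intermediate
19 | 3-{2-[2-(3,4-dimethoxyphenyl)-1,3-dioxolan-2-yl]ethyl}-2,6-dimethoxy-4-(trimethylsilyloxy)phenol | COc1cc(O[Si](C)(C)C)c(CCC2(OCCO2)c2ccc(OC)c(OC)c2)c(OC)c1O | intermediate
20 | 2-{2-[2-(3,4-dimethoxyphenyl)-1,3-dioxolan-2-yl]ethyl}-3,5-dimethoxybenzene-1,4-diol | COc1cc(O)c(CCC2(OCCO2)c2ccc(OC)c(OC)c2)c(OC)c1O | intermediate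
21 | 3-{2-[2-(3,4-dimethoxyphenyl)-1,3-dioxolan-2-yl]ethyl}-2,6-dimethoxycyclohexa-2,5-diene-1,4-dione | COC1=CC(=O)C(CCC2(OCCO2)c2ccc(OC)c(OC)c2)=C(OC)C1=O | intermediate
22 | evelynin, 3-[3-(3,4-dimethoxyphenyl)-3-oxopropyl]-2,6-dimethoxycyclohexa-2,5-diene-1,4-dione | COC1=CC(=O)C(CCC(=O)c2ccc(OC)c(OC)c2)=C(OC)C1=O | target

**Step count and risks**

Total step count: 9. Longest linear sequence: 7 steps (steps 2, 3, 4, 6, 7, 8, 9, from veratrole).

Steps most likely to fail:

1. Step 6. Migration of the silyl group between the two neighbouring oxygens of alkoxide 14, ionisation at the silyloxy-bearing carbon assisted by the enol ether, or C-acylation of the enol ether by the anhydride would scramble or destroy the substituent order. The fallback closes C1–C6 instead of C4–C5 and needs no transposition in the presence of the enol ether; it sets out from dimethyl squarate 9 and iodide 8. Alkyllithium 13, made from 8 as in step 6, is added to 9 at −78 °C. The resulting lithium 1-{2-[2-(3,4-dimethoxyphenyl)-1,3-dioxolan-2-yl]ethyl}-2,3-dimethoxy-4-oxocyclobut-2-en-1-olate F1 is quenched with (CF3CO)2O and then aq. NaHCO3 to give 3-{2-[2-(3,4-dimethoxyphenyl)-1,3-dioxolan-2-yl]ethyl}-4-methoxycyclobut-3-ene-1,2-dione F2. 1-Methoxyvinyllithium F3, from methyl vinyl ether 1 and t-BuLi in THF, should add to the more electrophilic carbonyl beside the methoxy-bearing carbon and give, after NH4Cl quench, 2-{2-[2-(3,4-dimethoxyphenyl)-1,3-dioxolan-2-yl]ethyl}-4-hydroxy-3-methoxy-4-(1-methoxyvinyl)cyclobut-2-en-1-one F4. Heating F4 in toluene should open it to (3Z)-2-{2-[2-(3,4-dimethoxyphenyl)-1,3-dioxolan-2-yl]ethyl}-4-hydroxy-3,5-dimethoxyhexa-1,3,5-trien-1-one F5, which closes onto its CH2 terminus to 2-{2-[2-(3,4-dimethoxyphenyl)-1,3-dioxolan-2-yl]ethyl}-4-hydroxy-3,5-dimethoxycyclohexa-2,4-dien-1-one F6 and tautomerises to hydroquinone 20. The route is rejoined at 20, with the Ag2O oxidation of step 8 and no fluoride.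

2. Step 7. The electrocyclisation must bond the ketene carbon to an oxygen-bearing, weakly nucleophilic alkene terminus that carries an inward methoxy group, so closure may be slow and the ketene may dimerise or be captured by the phenol already formed. The fallback abandons ring construction for radical C–H alkylation of a preformed quinone and sets out from veratrole 4. Friedel–Crafts acylation with succinic anhydride (AlCl3, CH2Cl2) gives 4-(3,4-dimethoxyphenyl)-4-oxobutanoic acid F7. Silver-catalysed persulfate decarboxylation of F7 (AgNO3 cat., (NH4)2S2O8, MeCN–H2O, 65 °C; Jacobsen–Torssell quinone alkylation) in the presence of excess commercial 2,6-dimethoxy-1,4-benzoquinone should attach the 3-aryl-3-oxopropyl radical at one of the two equivalent free ring positions. This comes back to the route at evelynin 22.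

3. Step 5. Fragmentation of the vinyllithium, incomplete O-silylation of the hindered alkoxide, or acid-triggered loss of the allylic oxygen during work-up (enal formation) would erode the supply of 12. The fallback sets the Z geometry by alkyne semihydrogenation and sets out from dimethyl squarate 9. Methoxyacetylene F8, from chloroacetaldehyde dimethyl acetal and NaNH2 in liquid NH3, is lithiated with n-BuLi to lithium methoxyacetylide F9 and added to 9 at −78 °C. The lithium 2,3-dimethoxy-1-(methoxyethynyl)-4-oxocyclobut-2-en-1-olate F10 so formed is silylated in the flask with TMSCl to 2,3-dimethoxy-4-(methoxyethynyl)-4-(trimethylsilyloxy)cyclobut-2-en-1-one F11. Hydrogenation over Pd/CaCO3 poisoned with Pb(OAc)2 and quinoline (H2, 1 atm, 0 °C) should deliver hydrogen syn and return the route at 12.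

**Further compounds**

F1 | step 6 | lithium 1-{2-[2-(3,4-dimethoxyphenyl)-1,3-dioxolan-2-yl]ethyl}-2,3-dimethoxy-4-oxocyclobut-2-en-1-olate | COC1=C(OC)C([O-])(CCC2(OCCO2)c2ccc(OC)c(OC)c2)C1=O.[Li+]
F2 | step 6 | 3-{2-[2-(3,4-dimethoxyphenyl)-1,3-dioxolan-2-yl]ethyl}-4-methoxycyclobut-3-ene-1,2-dione | COC1=C(CCC2(OCCO2)c2ccc(OC)c(OC)c2)C(=O)C1=O
F3 | step 6 | 1-methoxyvinyllithium | [Li]C(=C)OC
F4 | step 6 | 2-{2-[2-(3,4-dimethoxyphenyl)-1,3-dioxolan-2-yl]ethyl}-4-hydroxy-3-methoxy-4-(1-methoxyvinyl)cyclobut-2-en-1-one | C=C(OC)C1(O)C(OC)=C(CCC2(OCCO2)c2ccc(OC)c(OC)c2)C1=O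
F5 | step 6 | (3Z)-2-{2-[2-(3,4-dimethoxyphenyl)-1,3-dioxolan-2-yl]ethyl}-4-hydroxy-3,5-dimethoxyhexa-1,3,5-trien-1-one | O=C=C(CCC2(OCCO2)c2ccc(OC)c(OC)c2)/C(OC)=C(/O)C(=C)OC
F6 | step 6 | 2-{2-[2-(3,4-dimethoxyphenyl)-1,3-dioxolan-2-yl]ethyl}-4-hydroxy-3,5-dimethoxycyclohexa-2,4-dien-1-one | COC1=C(O)C(OC)=C(CCC2(OCCO2)c2ccc(OC)c(OC)c2)C(=O)C1
F7 | step 7 | 4-(3,4-dimethoxyphenyl)-4-oxobutanoic acid | COc1ccc(C(=O)CCC(=O)O)cc1OC
F8 | step 5 | methoxyacetylene | COC#C
F9 | step 5 | lithium methoxyacetylide | COC#C[Li]
F10 | step 5 | lithium 2,3-dimethoxy-1-(methoxyethynyl)-4-oxocyclobut-2-en-1-olate | COC#CC1([O-])C(OC)=C(OC)C1=O.[Li+]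
F11 | step 5 | 2,3-dimethoxy-4-(methoxyethynyl)-4-(trimethylsilyloxy)cyclobut-2-en-1-one | COC#CC1(O[Si](C)(C)C)C(OC)=C(OC)C1=O
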